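The readings come from a simulation with made-up constants, and the scatter is random.

In a one-step world, electrophile + nucleophile → product at equal charges, the reciprocal of the fraction of electrophile left climbs in a straight line with time. Its slope, the second-order rate constant times the electrophile charge, is what I carry.

| flask | electrophile | nucleophile | free base | remark | time |
|---|---|---|---|---|---|
| west | 20 mM | 1.05 equiv | 1.5 equiv | run made earlier |  |
| south-west | 20 mM | 1.05 equiv | 2.2 equiv | run made earlier |  |
| north-west | 20 mM | 1.6 equiv | 3 equiv | run made earlier |  |
| flask | 20 mM | 1.05 equiv | 3.00 equiv |  | 5.0 h |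

| run | time / h | electrophile / % | product / % |
|---|---|---|---|
| west | 0.500 | 63 | 43 |
| west | 1.33 | 35 | 67 |
| west | 2.50 | 19 | 78 |
| west | 4.00 | 12 | 88 |
| south-west | 1.00 | 40 | 59 |
| south-west | 2.00 | 20 | 76 |
| south-west | 3.00 | 16 | 84 |
| south-west | 4.00 | 9 | 88 |
| north-west | 1.00 | 22 | 77 |
| north-west | 2.00 | 8 | 93 |
| north-west | 3.00 | 1 | 98 |
| north-west | 4.00 | 2 | 100 |

(readings scatter by 1.5 percentage points)
* part of the electrophile that has reacted at 5.0 h
* share of the unused nucleophile that is free and not bound as protonated nucleophile, at 5.0 h
- what was read earlier has a scatter of 1.5 percentage points, one standard deviation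
- the earlier runs do not show how much of nucleophile is bound; that part of a forecast is a guess

With a nucleophile excess x, as a fraction of the charge, the fraction left is x divided by a quantity: one plus x, times the exponential of x times slope times time, less one. Reading this rule backwards with 0.0500, the last west reading gives 1.50 h⁻¹ and the last south-west reading 1.97 h⁻¹. The first north-west reading, with its larger excess, gives 1.41 h⁻¹. Their mean is my clock rate, 1.62 h⁻¹.

For the flask, where electrophile is the limiting reagent, equal charges would leave 11.0%, and the excess, a small correction, lowers this to 8.68%. Next come protonated nucleophile and free base. West and south-west differ in free base and read 12% and 9% of electrophile left at 4.00 h, with a scatter of 1.5 percentage points on each, so I add no correction and commit to 91.3% reacted. For the free share I have no number of my own.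

The forecast gives 92% reacted and 90% free, and says of the second, “This is a guess, because binding was never measured directly”.

The flask gives 90.6% reacted and 99.4% free.

    electrophile + nucleophile → acid set free + product (k = 1.30 L mol⁻¹ min⁻¹)
    nucleophile + acid set free ⇌ protonated nucleophile, settled at all times (K = 3000 L mol⁻¹)
    acid set free + free base ⇌ salt of the base (K = 5.80 × 10⁵ L mol⁻¹, k = 77.0 L mol⁻¹ min⁻¹)
    crystals ⇌ acid set free, rate k4*(cs4 - [acid set free]) while solid is left; crystals form when [acid set free] > cs4 (solubility = 5.60 mM, k = 0.570 min⁻¹)
    acid set free → by-product carried off (k = 0.880 min⁻¹)

The 9.4% of electrophile left in the flask reads back to a clock rate of 1.51 h⁻¹. At 0.560 h in the flask, the half-life of acid set free by the forward step to free base alone is 0.17 min, far shorter than the 0.560 h by which half of the main step's turnover up to 5.0 h is done, and at 5.0 h the free share stands at 99.4%. In the neighbour with 8.0 mM of electrophile, at the same equivalents and time, the clock rate scales with the charge to 0.650 h⁻¹, so the rule leaves 21.3% of the electrophile; the computed neighbour leaves 22.4%.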